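I count in one unit, the Rgt charge of a flask, and watch what share of it ends as Prd.

| flask | Sub | Rgt | time |
|---|---|---|---|
| Friday's | 250 mM | 375 mM |  |
| Wednesday's | 150 mM | 275 mM |  |
| Monday's | 750 mM | 375 mM |  |
| Tuesday's | 250 mM | 190 mM |  |
| Thursday's | 1800 mM | 375 mM | 13 min |

| Friday's run: time / min | Friday's run: [Prd] / mM | Wednesday's run: time / min | Wednesday's run: [Prd] / mM | Monday's run: time / min | Monday's run: [Prd] / mM | Tuesday's run: time / min | Tuesday's run: [Prd] / mM |
|---|---|---|---|---|---|---|---|
| 1.6 | 19.4 | 1.6 | 4.9 | 1.6 | 87.3 | 1.6 | 5.3 |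
| 3.2 | 34.4 | 3.2 | 12.1 | 3.2 | 166.4 | 3.2 | 10.2 |
| 4.9 | 46.0 | 4.9 | 12.1 | 4.9 | 195.5 | 4.9 | 11.4 |
| 6.5 | 54.1 | 6.5 | 14.1 | 6.5 | 207.7 | 6.5 | 12.8 |
| 8.1 | 58.9 | 8.1 | 15.5 | 8.1 | 206.8 | 8.1 | 15.0 |
| 9.8 | 61.0 | 9.8 | 14.4 | 9.8 | 210.2 | 9.8 | 13.4 |
| 11 | 63.5 | 11 | 14.9 | 11 | 209.1 | 11 | 14.4 |
| 13 | 61.1 | 13 | 16.3 | 13 | 210.8 | 13 | 14.2 |

(readings scatter by 1 mM)

- reaction order in [Rgt] at the outset, round the charge of the Friday's run, defined at two percent of the Sub turned into Prd
- reaction order in [Sub] at the outset, round the charge of the Friday's run, defined at two percent of the Sub turned into Prd (one fixed amount of Prd, the same in the runs compared)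
- Prd in the Thursday's run at 13 min, as a share of the Sub charged

- Overall: Sub + Rgt -> Prd.
- Constant volume, constant temperature.
- Readings of a species count what is bound in complexes too.
- "The second partner" is Rgt.
- An order is taken over about fifteen percent of the charge, up and down.

First I take the main step alone, one Rgt for each Prd. In Thursday's flask the Rgt charge is smaller than the Sub charge, so Rgt is the limiting reagent, and the whole unit turned into Prd makes 20.8% of the Sub.

The readings part from that picture. The readings of Friday's and Monday's flasks level off, and the last one has 16.3% of the Rgt charge as Prd in Friday's flask and 56.2% in Monday's. So I add a second process, a side loss of Rgt racing the main step. The last readings give 1.28 for Monday's flask and 0.195 for Friday's in one measure: the odds of Rgt, Prd at the plateau divided by the part of the Rgt charge not in Prd. With Monday's odds unchanged, my first estimate for Thursday's flask is 11.7% of its Sub.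

In this picture the odds compare the main step with the side loss over a whole run, and I read them from the plateaus, not from early rates. Monday's and Friday's flasks share a Rgt charge, so I compare those two. Monday's flask has 3.00 times the Sub of Friday's and 6.60 times the odds, which makes the odds go as Sub to the power 1.72. Carried to Thursday's Sub, that gives odds of 5.77, and my reckoning ends at 17.8% of the Sub.

The forecast reads the plateaus as “a reversible reaction whose product is stabilised by complexing”, a different road from mine. It gives 1.9 (1.5 to 2.3) for the order in Rgt, 1.25 (0.95 to 1.5) for the order in Sub, and 17.5% (15.5% to 19.5%) for Thursday's flask.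

The scheme behind the readings:

    2 Rgt ⇌ Rgt2, settled at all times (0.5030 M⁻¹)
    Sub + Rgt2 → Prd + Rgt (1.266 M⁻¹ min⁻¹)
    Rgt → Q (0.2676 min⁻¹)
    Sub + Rgt + Prd → 2 Prd (5.208 M⁻² min⁻¹)

Thursday's flask stands at 16.7% of its Sub at 13 min, and the orders at the outset are 1.8 in Rgt and 1.2 in Sub. Monday's flask runs 3.3 times as fast as Friday's where the same amount of Prd has been made, while the odds read from its last reading are 6.60 times Friday's, a larger ratio. Thursday's odds at 13 min come to 4.10, which is 3.19 times Monday's 1.28, with Prd equal to 80.4% of Thursday's Rgt charge.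

The runs come from a simulation for substances that don't exist.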